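The vessel is closed, stirred and held at one temperature, with the three charges present from the start.

free monomer 1.0 M; protic impurity 0.0500 M; initiator 3.0 mM; time 10 d

    free monomer + initiator → living end + monomer in chains (k1 = 17.0 M⁻¹ h⁻¹)
    free monomer + living end → monomer in chains + living end, rate k2*[living end]*[free monomer] (k2 = 136 M⁻¹ h⁻¹)
    monomer in chains + living end → free monomer + living end, rate k3*[living end] as long as [monomer in chains] is above zero (k3 = 90.5 h⁻¹)
    living end → dead end (k4 = 2.96 h⁻¹)
    protic impurity + free monomer → quenched substrate (k5 = 27.2 M⁻¹ h⁻¹)

- whether the average number of monomer units in a chain (chains begun, living or dead) reaches 30 by 10 d (no / yes)
- average number of monomer units in a chain (chains begun, living or dead) at 10 d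

- the average divides the monomer in chains by the number of chains begun, living and dead together
- run time (flask): 10 d

These constants seem to disagree with each other. A living end lasts 0.338 h on average and, at the charged c(free monomer), adds 45.9 units in that time, more than the 30 wanted, yet I expect shorter chains. The back step returns 30.6 units over the same life, whatever c(free monomer) is, as long as the chains hold monomer. So what to watch is the balance level, the c(free monomer) at which growth and the back step cancel and an end gains nothing, 0.665 M (the usual term is equilibrium monomer concentration). An end's net gain is the margin above this level, times the growth constant, times its life, and the first unit comes from the start of the chain.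

The protic impurity acts on a time of 0.0368 h and the initiator on 0.0588 h, both shorter than the life of an end. So I start growth from 0.950 M, which gives 14.1 units per chain. Chains of that length would hold 0.0422 M, so I go round again with the mean level during growth, 0.929 M. That gives 13.1 units, so my answer on reaching the wanted length is no.

The forecast says no and 13.1, within 12.5 to 13.8, on the ground that each chain gets “only a short window of net growth”.

The simulation gives no and 13.4. At 10.0 d this flask holds free monomer at 91.0% of its charge, 0.244 M above the balance level, with living end at 0 M. For the neighbour flask with 0.20 M of protic impurity, I reckon growth from 0.800 M, a margin of 0.135 M. The first round gives 7.18 units, and the second gives 6.69. That neighbour flask ends at 7.32.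

The numbers of this flask were drawn at random within sensible limits; what happens was integrated by code.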